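The cyclohexene ring is disconnected at C1–C2, the bond joining the tertiary carbinol C1 (bearing C7H2OBz) to the benzoyloxy carbon C2, whose oxygens are cis and lie trans to the C6 acetate. A samarium diiodide ketone–aldehyde pinacol coupling forms this bond, closes the six-membered carbocycle and sets both carbinol centres in one operation. Its precursor is an open-chain D-galactose-derived 1,6-keto aldehyde (C1 ketone carrying C7H2OBn, C2 aldehyde) with benzyl ethers on the C3/C4 oxygens, later excised to give the C3=C4 alkene, and a trans-acetonide on the C5/C6 oxygens, later the two acetates.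

Key step: step 12

Remark on the chemistry: ring atoms are numbered C1 (tertiary carbinol carbon carrying C7), C2 (CH–OBz), C3=C4, C5 and C6 (CH–OAc, C6 next to C1); β is the ring face of the C1 hydroxyl and α the opposite face; open-chain intermediates keep sugar numbering (sugar C6 becomes ring C1, sugar C1 ring C2, sugar C2–C5 ring C3–C6); methyl α-D-galactopyranoside is taken as the commercial entry to the D-galacto series; alcohol 14 is carried as a mixture at sugar C6 because step 10 oxidises that centre.

Step 1
Reactants: 1 methyl α-D-galactopyranoside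
Product: 2 methyl 4,6-O-benzylidene-α-D-galactopyranoside
Conditions: PhCH(OMe)2, CSA (cat.), MeCN, 50 °C
Reagents that add atoms: benzaldehyde dimethyl acetal, COC(OC)c1ccccc1
Why: Acid-catalysed transacetalisation ties O4 and O6 into the six-membered benzylidene acetal under thermodynamic control (phenyl equatorial), leaving only O2 and O3 free.

Step 2
Reactants: 2 methyl 4,6-O-benzylidene-α-D-galactopyranoside
Product: 3 methyl 2,3-di-O-benzyl-4,6-O-benzylidene-α-D-galactopyranoside
Conditions: NaH, BnBr, Bu4NI (cat.), DMF, 0 °C → rt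
Reagents that add atoms: benzyl bromide, BrCc1ccccc1
Why: Williamson etherification of the two remaining secondary hydroxyls, with no stereocentre touched.

Step 3
Reactants: 3 methyl 2,3-di-O-benzyl-4,6-O-benzylidene-α-D-galactopyranoside
Product: 4 2,3-di-O-benzyl-D-galactose diethyl dithioacetal
Conditions: EtSH, conc. HCl, 0 °C → rt
Reagents that add atoms: ethanethiol, CCS
Why: Mercaptolysis, the acid-promoted exchange of the methyl glycoside and the benzylidene acetal against thiol, opens the pyranose to the acyclic dithioacetal and frees O4, O5 and O6 while benzyl ethers and all four stereocentres are kept.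

Step 4
Reactants: 4 2,3-di-O-benzyl-D-galactose diethyl dithioacetal
Product: 5 2,3-di-O-benzyl-6-O-(tert-butyldiphenylsilyl)-D-galactose diethyl dithioacetal
Conditions: TBDPSCl, imidazole, DMF, 0 °C
Reagents that add atoms: tert-butyl(chloro)diphenylsilane, CC(C)(C)[Si](Cl)(c1ccccc1)c1ccccc1
Why: Sterically controlled silyl ether formation at the primary O6 in preference to the two secondary hydroxyls.

Step 5
Reactants: 5 2,3-di-O-benzyl-6-O-(tert-butyldiphenylsilyl)-D-galactose diethyl dithioacetal
Product: 6 2,3-di-O-benzyl-6-O-(tert-butyldiphenylsilyl)-4,5-O-isopropylidene-D-galactose diethyl dithioacetal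
Conditions: Me2C(OMe)2, CSA (cat.), acetone, rt
Reagents that add atoms: 2,2-dimethoxypropane, COC(C)(C)OC
Why: Acetalisation of the only remaining 1,2-diol, where the threo O4/O5 pair gives the unstrained trans-disubstituted dioxolane and the dithioacetal and silyl ether tolerate the mild acid.

Step 6
Reactants: 6 2,3-di-O-benzyl-6-O-(tert-butyldiphenylsilyl)-4,5-O-isopropylidene-D-galactose diethyl dithioacetal
Product: 7 2,3-di-O-benzyl-4,5-O-isopropylidene-D-galactose diethyl dithioacetal
Conditions: Bu4NF, THF, 0 °C → rt; H2O work-up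
Reagents that add atoms: none
Why: Fluoride-induced Si–O cleavage (desilylation) frees the primary alcohol while acetonide, benzyl ethers and dithioacetal are inert.

Step 7
Reactants: 7 2,3-di-O-benzyl-4,5-O-isopropylidene-D-galactose diethyl dithioacetal
Product: 8 2,3-di-O-benzyl-4,5-O-isopropylidene-D-galacto-hexodialdose 1-(diethyl dithioacetal)
Conditions: (COCl)2, DMSO, CH2Cl2, −78 °C; Et3N, −78 → 0 °C
Reagents that add atoms: none
Why: Swern oxidation is compatible with the dithioacetal, and the α-centre, being part of the trans-dioxolane, should not epimerise.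

Step 8
Reactants: 9 tributyltin hydride; 10 benzyl chloromethyl ether
Product: 12 tributyl[(benzyloxy)methyl]stannane, via tributylstannyllithium 11 (not isolated)
Conditions: LiN(iPr)2, THF, 0 °C; then 10, −78 °C → rt
Reagents that add atoms: none
Why: Deprotonation of the tin hydride gives the stannyl anion, which displaces chloride from the chloromethyl ether (SN2), the standard access to this α-alkoxystannane.

Step 9
Reactants: 8 2,3-di-O-benzyl-4,5-O-isopropylidene-D-galacto-hexodialdose 1-(diethyl dithioacetal); 12 tributyl[(benzyloxy)methyl]stannane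
Product: 14 2,3,7-tri-O-benzyl-4,5-O-isopropylidene-D-galacto-heptose diethyl dithioacetal (C6 epimer mixture), via (benzyloxy)methyllithium 13 (not isolated)
Conditions: 12, n-BuLi, THF, −78 °C; then 8, −78 °C; H2O
Reagents that add atoms: none
Why: Tin–lithium exchange gives the α-alkoxy organolithium, whose 1,2-addition to the aldehyde installs C7 with its oxygen; the new carbinol centre is left uncontrolled because the next step oxidises it.

Step 10
Reactants: 14 2,3,7-tri-O-benzyl-4,5-O-isopropylidene-D-galacto-heptose diethyl dithioacetal (C6 epimer mixture)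
Product: 15 2,3,7-tri-O-benzyl-4,5-O-isopropylidene-D-galacto-heptos-6-ulose 1-(diethyl dithioacetal)
Conditions: (COCl)2, DMSO, CH2Cl2, −78 °C; Et3N, −78 → 0 °C
Reagents that add atoms: none
Why: Swern oxidation converges both carbinol epimers on the ketone without touching sulfur or the trans-dioxolane α-centre.

Step 11
Reactants: 15 2,3,7-tri-O-benzyl-4,5-O-isopropylidene-D-galacto-heptos-6-ulose 1-(diethyl dithioacetal)
Product: 16 2,3,7-tri-O-benzyl-4,5-O-isopropylidene-aldehydo-D-galacto-heptos-6-ulose
Conditions: I2, NaHCO3, acetone–H2O, 0 °C → rt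
Reagents that add atoms: water, O
Why: Iodine-promoted hydrolysis of the dithioacetal under bicarbonate buffering releases the aldehyde without acid, so the acetonide and the α-benzyloxy centre should survive; the crude keto aldehyde is used at once.

Step 12
Reactants: 16 2,3,7-tri-O-benzyl-4,5-O-isopropylidene-aldehydo-D-galacto-heptos-6-ulose
Product: 17 3,4-di-O-benzyl-1-C-[(benzyloxy)methyl]-5,6-O-isopropylidene-cyclohexane-1,2,3,4,5,6-hexol (1-OH β, 2-OH β, 3-OBn α, 4-OBn β, 5-O β, 6-O α, C7 α)
Conditions: SmI2 (3 equiv), t-BuOH (3 equiv), THF, −78 °C → rt, slow addition of 16; aqueous work-up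
Reagents that add atoms: none
Why: SmI2 transfers one electron to the C2 aldehyde, the more easily reduced carbonyl, and the resulting trivalent-samarium ketyl adds through carbon to the C1 ketone held on the same metal centre; a second equivalent reduces the alkoxy radical and work-up protonates the samarium diolate. The closest known reaction type is the SmI2 pinacol carbocyclisation of sugar-derived 1,6-dialdehydes and keto aldehydes to cyclitol cis-diols. The carbocycle closes in 6-exo-trig fashion (ketyl carbon onto the C=O carbon) through a chair-like transition state in which the trans-dioxolane on C5/C6 holds the two carbonyl termini gauche. The C2 centre is controlled by the adjacent C3 benzyloxy group, the ketyl oxygen taking the position anti to it to minimise dipole and steric repulsion, and the C1 centre is controlled by samarium bridging both oxygens, which delivers the C1 oxygen cis to the C2 oxygen and thus trans to the C6 acetonide oxygen. The step needs the cis-diol on the β face and ring closure faster than reductive cleavage of the α-alkoxy ketone; the first is secured because the C3 and C6 oxygens both lie on the α face and so direct to the same side, the second by ketyl formation at the aldehyde, low temperature and slow addition of 16.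

Step 13
Reactants: 17 3,4-di-O-benzyl-1-C-[(benzyloxy)methyl]-5,6-O-isopropylidene-cyclohexanehexol
Product: 18 2-O-benzoyl-3,4-di-O-benzyl-1-C-[(benzyloxy)methyl]-5,6-O-isopropylidene-cyclohexanehexol (configuration as 17)
Conditions: BzCl, pyridine, DMAP (cat.), CH2Cl2, 0 °C → rt
Reagents that add atoms: benzoyl chloride, O=C(Cl)c1ccccc1
Why: Esterification of the single secondary hydroxyl (C2), the tertiary C1 hydroxyl being too hindered to acylate.

Step 14
Reactants: 18 2-O-benzoyl-3,4-di-O-benzyl-1-C-[(benzyloxy)methyl]-5,6-O-isopropylidene-cyclohexanehexol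
Product: 19 2-O-benzoyl-1-C-(hydroxymethyl)-5,6-O-isopropylidene-cyclohexanehexol (1-OH β, 2-OBz β, 3-OH α, 4-OH β, 5-O β, 6-O α)
Conditions: H2 (1 atm), Pd(OH)2 on carbon, EtOAc–EtOH, rt
Reagents that add atoms: none
Why: Catalytic hydrogenolysis removes the three benzyl ethers, while the benzoate and the acetonide are stable under neutral conditions.

Step 15
Reactants: 19 2-O-benzoyl-1-C-(hydroxymethyl)-5,6-O-isopropylidene-cyclohexanehexol
Product: 20 2-O-benzoyl-1-C-[(benzoyloxy)methyl]-5,6-O-isopropylidene-cyclohexanehexol (free 1-OH β, 3-OH α, 4-OH β)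
Conditions: BzCl (1.05 equiv), pyridine, CH2Cl2, −30 °C
Reagents that add atoms: benzoyl chloride, O=C(Cl)c1ccccc1
Why: Kinetically selective esterification of the primary C7 hydroxyl, since the C3 and C4 hydroxyls are secondary and axial in the chair fixed by the trans-fused acetonide and the C1 hydroxyl is tertiary.

Step 16
Reactants: 20 2-O-benzoyl-1-C-[(benzoyloxy)methyl]-5,6-O-isopropylidene-cyclohexanehexol
Product: 21 2β-benzoyloxy-1α-[(benzoyloxy)methyl]-5β,6α-(isopropylidenedioxy)cyclohex-3-en-1β-ol
Conditions: PPh3, imidazole, I2, toluene, reflux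
Reagents that add atoms: none
Why: Garegg–Samuelsson olefination, in which the vicinal trans-diol is activated as alkoxyphosphonium ions, iodide displaces with inversion and the β-iodo phosphonium intermediate undergoes reductive elimination to the C3=C4 alkene, is known for trans-diols of pyranosides and cyclitols and should leave the tertiary hydroxyl, esters and acetonide untouched.

Step 17
Reactants: 21 2β-benzoyloxy-1α-[(benzoyloxy)methyl]-5β,6α-(isopropylidenedioxy)cyclohex-3-en-1β-ol
Product: 22 2β-benzoyloxy-1α-[(benzoyloxy)methyl]cyclohex-3-ene-1β,5β,6α-triol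
Conditions: AcOH–H2O (4:1), 45 °C
Reagents that add atoms: none
Why: Acid hydrolysis of the strained trans-fused isopropylidene acetal, under which benzoates and the allylic C–O bonds are stable.

Step 18
Reactants: 22 2β-benzoyloxy-1α-[(benzoyloxy)methyl]cyclohex-3-ene-1β,5β,6α-triol
Product: 23 target, (1S,2S,5R,6S) in the numbering used here
Conditions: Ac2O, pyridine, rt
Reagents that add atoms: acetic anhydride, CC(=O)OC(C)=O
Why: Acetylation of the two secondary hydroxyls at C5 and C6, the tertiary C1 hydroxyl remaining free in the absence of stronger activation.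

Compound list
1 | methyl α-D-galactopyranoside | CO[C@@H]1[C@H](O)[C@@H](O)[C@@H](O)[C@@H](CO)O1 | starting material
2 | methyl 4,6-O-benzylidene-α-D-galactopyranoside (phenyl equatorial) | CO[C@@H]1[C@H](O)[C@@H](O)[C@H]2O[C@@H](c3ccccc3)OC[C@H]2O1 | intermediate
3 | methyl 2,3-di-O-benzyl-4,6-O-benzylidene-α-D-galactopyranoside | CO[C@@H]1[C@H](OCc3ccccc3)[C@@H](OCc3ccccc3)[C@H]2O[C@@H](c3ccccc3)OC[C@H]2O1 | intermediate
4 | 2,3-di-O-benzyl-D-galactose diethyl dithioacetal | CCSC(SCC)[C@H](OCc1ccccc1)[C@@H](OCc1ccccc1)[C@@H](O)[C@H](O)CO | intermediate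
5 | 2,3-di-O-benzyl-6-O-(tert-butyldiphenylsilyl)-D-galactose diethyl dithioacetal | CCSC(SCC)[C@H](OCc1ccccc1)[C@@H](OCc1ccccc1)[C@@H](O)[C@H](O)CO[Si](c1ccccc1)(c1ccccc1)C(C)(C)C | intermediate
6 | 2,3-di-O-benzyl-6-O-(tert-butyldiphenylsilyl)-4,5-O-isopropylidene-D-galactose diethyl dithioacetal | CCSC(SCC)[C@H](OCc1ccccc1)[C@@H](OCc1ccccc1)[C@H]1OC(C)(C)O[C@@H]1CO[Si](c1ccccc1)(c1ccccc1)C(C)(C)C | intermediate
7 | 2,3-di-O-benzyl-4,5-O-isopropylidene-D-galactose diethyl dithioacetal | CCSC(SCC)[C@H](OCc1ccccc1)[C@@H](OCc1ccccc1)[C@H]1OC(C)(C)O[C@@H]1CO | intermediate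
8 | 2,3-di-O-benzyl-4,5-O-isopropylidene-D-galacto-hexodialdose 1-(diethyl dithioacetal) | CCSC(SCC)[C@H](OCc1ccccc1)[C@@H](OCc1ccccc1)[C@H]1OC(C)(C)O[C@@H]1C=O | intermediate
9 | tributyltin hydride | CCCC[SnH](CCCC)CCCC | starting material
10 | benzyl chloromethyl ether | ClCOCc1ccccc1 | starting material
11 | tributylstannyllithium | [Li][Sn](CCCC)(CCCC)CCCC | intermediate (not isolated)
12 | tributyl[(benzyloxy)methyl]stannane | CCCC[Sn](CCCC)(CCCC)COCc1ccccc1 | intermediate
13 | (benzyloxy)methyllithium | [Li]COCc1ccccc1 | intermediate (not isolated)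
14 | 2,3,7-tri-O-benzyl-4,5-O-isopropylidene-D-galacto-heptose diethyl dithioacetal, both C6 epimers | CCSC(SCC)[C@H](OCc1ccccc1)[C@@H](OCc1ccccc1)[C@H]1OC(C)(C)O[C@@H]1C(O)COCc1ccccc1 | intermediate
15 | 2,3,7-tri-O-benzyl-4,5-O-isopropylidene-D-galacto-heptos-6-ulose 1-(diethyl dithioacetal) | CCSC(SCC)[C@H](OCc1ccccc1)[C@@H](OCc1ccccc1)[C@H]1OC(C)(C)O[C@@H]1C(=O)COCc1ccccc1 | intermediate
16 | 2,3,7-tri-O-benzyl-4,5-O-isopropylidene-aldehydo-D-galacto-heptos-6-ulose | O=C[C@H](OCc1ccccc1)[C@@H](OCc1ccccc1)[C@H]1OC(C)(C)O[C@@H]1C(=O)COCc1ccccc1 | intermediate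
17 | 3,4-di-O-benzyl-1-C-[(benzyloxy)methyl]-5,6-O-isopropylidene-cyclohexanehexol (1-OH β, 2-OH β, 3-OBn α, 4-OBn β, 5-O β, 6-O α) | O[C@H]1[C@H](OCc2ccccc2)[C@@H](OCc2ccccc2)[C@H]2OC(C)(C)O[C@@H]2[C@]1(O)COCc1ccccc1 | intermediate
18 | 2-O-benzoyl derivative of 17 | O=C(c1ccccc1)O[C@H]1[C@H](OCc2ccccc2)[C@@H](OCc2ccccc2)[C@H]2OC(C)(C)O[C@@H]2[C@]1(O)COCc1ccccc1 | intermediate
19 | 2-O-benzoyl-1-C-(hydroxymethyl)-5,6-O-isopropylidene-cyclohexanehexol (configuration as 17) | O=C(c1ccccc1)O[C@H]1[C@H](O)[C@@H](O)[C@H]2OC(C)(C)O[C@@H]2[C@]1(O)CO | intermediate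
20 | 2-O-benzoyl-1-C-[(benzoyloxy)methyl]-5,6-O-isopropylidene-cyclohexanehexol (free 1-OH β, 3-OH α, 4-OH β) | O=C(c1ccccc1)O[C@H]1[C@H](O)[C@@H](O)[C@H]2OC(C)(C)O[C@@H]2[C@]1(O)COC(=O)c1ccccc1 | intermediate
21 | 2β-benzoyloxy-1α-[(benzoyloxy)methyl]-5β,6α-(isopropylidenedioxy)cyclohex-3-en-1β-ol | O=C(c1ccccc1)O[C@H]1C=C[C@H]2OC(C)(C)O[C@@H]2[C@]1(O)COC(=O)c1ccccc1 | intermediate
22 | 2β-benzoyloxy-1α-[(benzoyloxy)methyl]cyclohex-3-ene-1β,5β,6α-triol | O=C(c1ccccc1)O[C@H]1C=C[C@@H](O)[C@H](O)[C@]1(O)COC(=O)c1ccccc1 | intermediate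
23 | target | CC(=O)O[C@@H]1C=C[C@H](OC(=O)c2ccccc2)[C@@](O)(COC(=O)c2ccccc2)[C@H]1OC(C)=O | target

Total step count: 18. Longest linear sequence: 17 steps (steps 1–7 and 9–18, from methyl α-D-galactopyranoside); step 8 is a one-step side branch.

Steps most likely to fail

Step 12. The ketyl cyclisation may show poor facial selectivity (cis-diol on the α face or a trans-diol), because the acetonide-fixed chair places the C3 and C4 benzyloxy groups axial. It may also lose material to reductive cleavage of the C–O bonds flanking the ketone or to simple reduction of the aldehyde. The fallback closes the same C1–C2 bond by metathesis and sets the diol afterwards. It sets out from 16, which would be methylenated at both carbonyls (Ph3PCH3Br, KOtBu, THF, −78 → 0 °C) to 3,4-bis(benzyloxy)-7-[(benzyloxy)methyl]-5,6-O-isopropylideneocta-1,7-diene-5,6-diol F1. Ring-closing metathesis with second-generation Grubbs catalyst (CH2Cl2, 40 °C) should give 3α,4β-bis(benzyloxy)-1-[(benzyloxy)methyl]-5β,6α-(isopropylidenedioxy)cyclohex-1-ene F2. Dihydroxylation (OsO4 cat., N-methylmorpholine N-oxide, acetone–H2O) is expected to add syn to the face opposite the allylic oxygens at C3 and C6, the usual outcome for allylic ethers, and so returns to the route at 17.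

Step 16. The phosphonium–iodide sequence may stall on the hindered, conformationally fixed trans-diol, or be diverted by participation of the neighbouring C2 benzoate. The fallback is a sulfonate-based reductive elimination that needs only one displacement, at C4, remote from the benzoate. It sets out from 20, which would be mesylated (MsCl, pyridine, 0 °C) to the 3,4-di-O-methanesulfonyl derivative of 20 F3. Tipson–Cohen elimination (NaI, Zn, DMF, 100 °C) returns to the route at 21.

Step 3. Prolonged exposure to strong acid may let O4 recapture the thionium ion to give ethyl 1-thiofuranosides, or may erode the benzyl ethers, because cleavage of the methyl pyranoside is slow. The fallback separates acetal hydrolysis from thioacetal formation. It sets out from 3, which would be hydrolysed (H2SO4, AcOH–H2O, 80 °C) to 2,3-di-O-benzyl-D-galactopyranose F4. Brief treatment of this hemiacetal with EtSH and conc. HCl at 0 °C returns to the route at 4.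

Further compounds
F1 | step 12 | 3,4-bis(benzyloxy)-7-[(benzyloxy)methyl]-5,6-O-isopropylideneocta-1,7-diene-5,6-diol (sugar configuration of 16) | C=C[C@H](OCc1ccccc1)[C@@H](OCc1ccccc1)[C@H]1OC(C)(C)O[C@@H]1C(=C)COCc1ccccc1
F2 | step 12 | 3α,4β-bis(benzyloxy)-1-[(benzyloxy)methyl]-5β,6α-(isopropylidenedioxy)cyclohex-1-ene | C(OCc1ccccc1)C1=C[C@H](OCc2ccccc2)[C@@H](OCc2ccccc2)[C@H]2OC(C)(C)O[C@@H]21
F3 | step 16 | 3,4-di-O-methanesulfonyl derivative of 20 | O=C(c1ccccc1)O[C@H]1[C@H](OS(C)(=O)=O)[C@@H](OS(C)(=O)=O)[C@H]2OC(C)(C)O[C@@H]2[C@]1(O)COC(=O)c1ccccc1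
F4 | step 3 | 2,3-di-O-benzyl-D-galactopyranose (anomeric mixture) | OC1[C@H](OCc2ccccc2)[C@@H](OCc2ccccc2)[C@@H](O)[C@@H](CO)O1
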